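**Strategy.** In 2-oxaspiro[4.5]decane numbering the carbocycle of the target is a cyclohexene whose C7=C8 alkene sits between two oxygenated carbons, the C6 ketone and the C9 acetoxy carbon, with spiro C5 and C10H2 completing the ring. Cutting C5–C6 and C9–C10 therefore leads to a symmetric 1,4-dioxygenated butadiene and a 2-substituted acrolein whose α-carbon becomes C5. One catalytic enantioselective Diels–Alder reaction makes both bonds, the ring, and the C5 and C9 stereocentres (plus C6, later oxidised); the formyl group then takes up the side chain and the ester arm closes the spirolactone. The precursors are achiral: (E,E)-1,4-diacetoxybutadiene and methyl 3-formylbut-3-enoate.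

Key step: step 4

Assumption: the facial sense of the boron catalyst is taken from its known adducts with 2-bromoacrolein and methacrolein, which assigns the required addition to the (R)-prolinol-derived catalyst; for the chromium ligand of step 5 the antipode that adds to the Re face of the formyl group is used.

Numbering note: spiro compounds 12–15 use C1 (lactone carbinol), O2, C3 (lactone C=O), C4, C5 (spiro), C6–C10 (carbocycle).

**Step 1**
Reactants: 1 methyl 4-oxobutanoate; 2 formaldehyde (37 % aqueous)
Product: 3 methyl 3-formylbut-3-enoate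
Conditions: aq. CH2O (1.0 equiv), pyrrolidine (10 mol %), EtCO2H (10 mol %), i-PrOH, 45 °C, short reaction time; used fresh
Reagents that add atoms: none
Why: Amine/acid-catalysed Mannich condensation of the enamine of 1 with formaldehyde and β-elimination of the amine (organocatalytic α-methylenation of an aldehyde) gives the 2-substituted acrolein, and a short reaction time with direct use limits migration of the alkene into conjugation with the ester.

**Step 2**
Reactants: 4 pent-1-en-4-yne
Product: 6 (1E)-1-iodo-2-methylpenta-1,4-diene, via dimethyl[(1E)-2-methylpenta-1,4-dien-1-yl]alane 5 (not isolated)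
Conditions: Me3Al (2 equiv), Cp2ZrCl2 (20 mol %), CH2Cl2, 0 °C→rt; then I2, THF, −30→0 °C
Reagents that add atoms: trimethylaluminium, C[Al](C)C; iodine, II
Why: Zirconium-catalysed syn-carboalumination of the terminal alkyne (Negishi carboalumination) puts methyl on the internal carbon and aluminium on the terminus, and iodinolysis of the C–Al bond with retention gives the E-iodoalkene, while the monosubstituted alkene is carbometallated far more slowly.

**Step 3**
Reactants: 6 (1E)-1-iodo-2-methylpenta-1,4-diene; 7 2-methylbut-3-en-2-ol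
Product: 8 (3E,6E)-7-iodo-2,6-dimethylhepta-3,6-dien-2-ol
Conditions: Hoveyda–Grubbs II (5 mol %), 7 (5 equiv), 1,4-benzoquinone (10 mol %), CH2Cl2, 40 °C
Reagents that add atoms: none
Why: Olefin cross-metathesis joins the terminal vinyl group of 6 to the slowly dimerising partner 7, the trisubstituted iodoalkene being inert to the ruthenium carbene, the bulky carbinol end enforcing the E-alkene, and benzoquinone suppressing hydride-mediated migration of the skipped diene.

**Step 4**
Reactants: 3 methyl 3-formylbut-3-enoate; 9 (1E,3E)-buta-1,3-diene-1,4-diyl diacetate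
Product: 10 methyl 2-[(1S,2S,5S)-2,5-diacetoxy-1-formylcyclohex-3-en-1-yl]acetate (formyl cis to both acetoxy groups)
Conditions: (R)-B-(o-tolyl) oxazaborolidine from (R)-α,α-diphenylprolinol (20 mol %), Tf2NH (17 mol %), 9 (2 equiv), CH2Cl2, −78→−20 °C
Reagents that add atoms: none
Why: The N-protonated oxazaborolidine binds the formyl oxygen of 3 (a formyl C–H···O contact to the catalyst oxygen fixes the enal geometry) and lowers its LUMO, so that diene 9 adds in a concerted, asynchronous [4πs+2πs] cycloaddition. The closest known reaction type is the oxazaborolidinium-catalysed enantioselective Diels–Alder reaction of 2-substituted acroleins such as methacrolein and 2-bromoacrolein with acyclic dienes, combined with the known thermal cycloadditions of 1,4-diacetoxybutadiene. The cyclohexene ring closes by intermolecular [4+2] annulation, the C1–C2 and C5–C6 bonds of 10 forming on one face of each partner. C2 and C5 become cis because the E,E geometry of the diene is transferred suprafacially; C1 is set relative to them by the formyl-endo transition state that acyclic 1-oxygenated dienes normally adopt with α-substituted acroleins (the CH2CO2Me arm points away from the diene), and in the absolute sense by the catalyst aryl group, which shields one α-face so that the diene adds to the Re face of the α-carbon. The step needs only endo and enantioface selectivity: regiochemistry does not arise because the two diene termini are equivalent, and the formyl group is the single two-point binding site of 3 for the catalyst.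

**Step 5**
Reactants: 10 methyl 2-[(1S,2S,5S)-2,5-diacetoxy-1-formylcyclohex-3-en-1-yl]acetate; 8 (3E,6E)-7-iodo-2,6-dimethylhepta-3,6-dien-2-ol
Product: 11 methyl 2-[(1R,2S,5S)-2,5-diacetoxy-1-[(1R,2E,5E)-1,7-dihydroxy-3,7-dimethylocta-2,5-dien-1-yl]cyclohex-3-en-1-yl]acetate
Conditions: CrCl2 (4 equiv), NiCl2 (2 mol %), enantiopure N-[2-(4-isopropyl-4,5-dihydrooxazol-2-yl)-6-methylphenyl]methanesulfonamide (4.4 equiv), Et3N, THF, rt; crude product taken on
Reagents that add atoms: none
Why: Nickel inserts into the C–I bond with retention and transmetallation gives an alkenylchromium(III) species that adds to the non-enolisable neopentyl aldehyde (Nozaki–Hiyama–Kishi reaction) without touching ester, acetates or the free tertiary alcohol, the chiral sulfonamide ligand on chromium directing the alkenyl group to the Re face of the formyl group and so setting the (R)-carbinol.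

**Step 6**
Reactants: 11 methyl 2-[(1R,2S,5S)-2,5-diacetoxy-1-[(1R,2E,5E)-1,7-dihydroxy-3,7-dimethylocta-2,5-dien-1-yl]cyclohex-3-en-1-yl]acetate
Product: 13 (1R,5S,6S,9S)-6,9-dihydroxy-1-[(1E,4E)-6-hydroxy-2,6-dimethylhepta-1,4-dien-1-yl]-2-oxaspiro[4.5]dec-7-en-3-one, via spirolactone diacetate 12 (not isolated)
Conditions: K2CO3 (0.2 equiv), MeOH, 0 °C→rt; AcOH quench, concentrate
Reagents that add atoms: none
Why: The secondary alkoxide closes the γ-lactone on the methyl ester by 5-exo-trig acyl substitution helped by the quaternary carbon (Thorpe–Ingold effect) and base-catalysed transesterification with methanol removes both acetates; any 12 already formed in step 5 converges here, the strain-free spirolactone is expected to prevail over a trans-fused lactone to the C6 hydroxyl, and no stereocentre is touched.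

**Step 7**
Reactants: 13 (1R,5S,6S,9S)-6,9-dihydroxy-1-[(1E,4E)-6-hydroxy-2,6-dimethylhepta-1,4-dien-1-yl]-2-oxaspiro[4.5]dec-7-en-3-one
Product: 14 (1R,5S,6S,9S)-6-hydroxy-1-[(1E,4E)-6-hydroxy-2,6-dimethylhepta-1,4-dien-1-yl]-3-oxo-2-oxaspiro[4.5]dec-7-en-9-yl acetate
Conditions: Ac2O (1.2 equiv), pyridine, CH2Cl2, −20→0 °C (no DMAP)
Reagents that add atoms: acetic anhydride, CC(=O)OC(C)=O
Why: Acylation without a nucleophilic catalyst discriminates sterically, so the C9 carbinol flanked by CH2 and CH= reacts while the neopentyl-type C6 carbinol beside the spiro carbon and the tertiary side-chain carbinol are left.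

**Step 8**
Reactants: 14 (1R,5S,6S,9S)-6-hydroxy-1-[(1E,4E)-6-hydroxy-2,6-dimethylhepta-1,4-dien-1-yl]-3-oxo-2-oxaspiro[4.5]dec-7-en-9-yl acetate
Product: 15 (+)-miliusane XVII, (1R,5R,9S)-1-[(1E,4E)-6-hydroxy-2,6-dimethylhepta-1,4-dien-1-yl]-3,6-dioxo-2-oxaspiro[4.5]dec-7-en-9-yl acetate
Conditions: Dess–Martin periodinane (1.5 equiv), NaHCO3, CH2Cl2, 0 °C→rt
Reagents that add atoms: none
Why: Dess–Martin oxidation turns the remaining secondary allylic carbinol into the enone under buffered, non-basic conditions, the tertiary alcohol being inert, the spiro carbon having no α-hydrogen and C9 not being epimerisable.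

**Compound list**
1 | methyl 4-oxobutanoate | COC(=O)CCC=O | starting material
2 | formaldehyde | C=O | starting material
3 | methyl 3-formylbut-3-enoate | COC(=O)CC(=C)C=O | intermediate
4 | pent-1-en-4-yne | C=CCC#C | starting material
5 | dimethyl[(1E)-2-methylpenta-1,4-dien-1-yl]alane | C=CC/C(C)=C/[Al](C)C | intermediate
6 | (1E)-1-iodo-2-methylpenta-1,4-diene | C=CC/C(C)=C/I | intermediate
7 | 2-methylbut-3-en-2-ol | CC(C)(O)C=C | starting material
8 | (3E,6E)-7-iodo-2,6-dimethylhepta-3,6-dien-2-ol | CC(C)(O)/C=C/C/C(C)=C/I | intermediate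
9 | (1E,3E)-buta-1,3-diene-1,4-diyl diacetate | CC(=O)O/C=C/C=C/OC(C)=O | starting material
10 | methyl 2-[(1S,2S,5S)-2,5-diacetoxy-1-formylcyclohex-3-en-1-yl]acetate | CC(=O)O[C@@H]1C=C[C@H](OC(C)=O)[C@@](C=O)(CC(=O)OC)C1 | intermediate
11 | methyl 2-[(1R,2S,5S)-2,5-diacetoxy-1-[(1R,2E,5E)-1,7-dihydroxy-3,7-dimethylocta-2,5-dien-1-yl]cyclohex-3-en-1-yl]acetate | CC(=O)O[C@@H]1C=C[C@H](OC(C)=O)[C@@]([C@H](O)/C=C(\C)C/C=C/C(C)(C)O)(CC(=O)OC)C1 | intermediate
12 | (1R,5S,6S,9S)-1-[(1E,4E)-6-hydroxy-2,6-dimethylhepta-1,4-dien-1-yl]-3-oxo-2-oxaspiro[4.5]dec-7-ene-6,9-diyl diacetate | CC(=O)O[C@@H]1C=C[C@H](OC(C)=O)[C@@]2(CC(=O)O[C@@H]2/C=C(\C)C/C=C/C(C)(C)O)C1 | intermediate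
13 | (1R,5S,6S,9S)-6,9-dihydroxy-1-[(1E,4E)-6-hydroxy-2,6-dimethylhepta-1,4-dien-1-yl]-2-oxaspiro[4.5]dec-7-en-3-one | O[C@@H]1C=C[C@H](O)[C@@]2(CC(=O)O[C@@H]2/C=C(\C)C/C=C/C(C)(C)O)C1 | intermediate
14 | (1R,5S,6S,9S)-6-hydroxy-1-[(1E,4E)-6-hydroxy-2,6-dimethylhepta-1,4-dien-1-yl]-3-oxo-2-oxaspiro[4.5]dec-7-en-9-yl acetate | CC(=O)O[C@@H]1C=C[C@H](O)[C@@]2(CC(=O)O[C@@H]2/C=C(\C)C/C=C/C(C)(C)O)C1 | intermediate
15 | (+)-miliusane XVII, (1R,5R,9S)-1-[(1E,4E)-6-hydroxy-2,6-dimethylhepta-1,4-dien-1-yl]-3,6-dioxo-2-oxaspiro[4.5]dec-7-en-9-yl acetate | CC(=O)O[C@@H]1C=CC(=O)[C@@]2(CC(=O)O[C@@H]2/C=C(\C)C/C=C/C(C)(C)O)C1 | target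

**Step count.** Total: 8 steps. Longest linear sequence: 6 steps (steps 1, 4, 5, 6, 7, 8; the side-chain branch through steps 2 and 3 is equally long).

**Steps most likely to fail**

Step 4. The acetoxy-substituted diene may be too weakly nucleophilic for the catalyst-bound enal at the temperatures where the cationic boron catalyst remains selective. Conversion could then stall, or acid-induced decomposition of diene and dienophile and erosion of endo and facial selectivity at higher temperature could take over. The fallback sets out from 3 and 9 and gives up asymmetric catalysis for resolution. The cycloaddition is run thermally in toluene at about 100 °C with a radical inhibitor, the mode in which this diene is known to add to acrylic dienophiles. The formyl-endo racemate is purified and resolved on a chiral stationary phase by preparative SFC. This removes the enantiomer methyl 2-[(1R,2R,5R)-2,5-diacetoxy-1-formylcyclohex-3-en-1-yl]acetate F1 and delivers 10, where the route is rejoined.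

Step 5. Facial selectivity at the hindered neopentyl formyl group may be poor if the substrate bias overrides the ligand, and the addition may be slow enough for nickel to begin ionising the allylic acetates. The fallback sets out from 10 and 8 and moves stereocontrol from C–C bond formation to a ketone reduction. A ligand-free Ni/Cr coupling in DMSO should give 11 together with its carbinol epimer methyl 2-[(1R,2S,5S)-2,5-diacetoxy-1-[(1S,2E,5E)-1,7-dihydroxy-3,7-dimethylocta-2,5-dien-1-yl]cyclohex-3-en-1-yl]acetate F2. The mixture is oxidised at once, before lactonisation, with Dess–Martin periodinane to the enone methyl 2-[(1S,2S,5S)-2,5-diacetoxy-1-[(2E,5E)-7-hydroxy-3,7-dimethylocta-2,5-dienoyl]cyclohex-3-en-1-yl]acetate F3. Corey–Bakshi–Shibata reduction with the (S)-oxazaborolidine and catecholborane, with the quaternary ring carbon as the large group, should return the (R)-carbinol 11, where the route is rejoined.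

Step 7. Site selectivity between the two secondary allylic hydroxyls may be lost, giving acetylation at C6 or bis-acetylation. The fallback sets out from 13 and replaces direct acetylation by a more size-sensitive protection, with the acetate installed last. Silylation with TBSCl and imidazole in DMF at 0 °C should give the C9 ether (1R,5S,6S,9S)-9-[(tert-butyldimethylsilyl)oxy]-6-hydroxy-1-[(1E,4E)-6-hydroxy-2,6-dimethylhepta-1,4-dien-1-yl]-2-oxaspiro[4.5]dec-7-en-3-one F4. Dess–Martin oxidation gives the enone (1R,5R,9S)-9-[(tert-butyldimethylsilyl)oxy]-1-[(1E,4E)-6-hydroxy-2,6-dimethylhepta-1,4-dien-1-yl]-2-oxaspiro[4.5]dec-7-ene-3,6-dione F5. Desilylation with pyridine-buffered HF·pyridine gives (1R,5R,9S)-9-hydroxy-1-[(1E,4E)-6-hydroxy-2,6-dimethylhepta-1,4-dien-1-yl]-2-oxaspiro[4.5]dec-7-ene-3,6-dione F6. Its only secondary hydroxyl is acetylated with Ac2O and pyridine to give 15 directly.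

**Further compounds**
F1 | step 4 | methyl 2-[(1R,2R,5R)-2,5-diacetoxy-1-formylcyclohex-3-en-1-yl]acetate (enantiomer of 10 in the racemate) | CC(=O)O[C@H]1C=C[C@@H](OC(C)=O)[C@](C=O)(CC(=O)OC)C1
F2 | step 5 | methyl 2-[(1R,2S,5S)-2,5-diacetoxy-1-[(1S,2E,5E)-1,7-dihydroxy-3,7-dimethylocta-2,5-dien-1-yl]cyclohex-3-en-1-yl]acetate | CC(=O)O[C@@H]1C=C[C@H](OC(C)=O)[C@@]([C@@H](O)/C=C(\C)C/C=C/C(C)(C)O)(CC(=O)OC)C1
F3 | step 5 | methyl 2-[(1S,2S,5S)-2,5-diacetoxy-1-[(2E,5E)-7-hydroxy-3,7-dimethylocta-2,5-dienoyl]cyclohex-3-en-1-yl]acetate | CC(=O)O[C@@H]1C=C[C@H](OC(C)=O)[C@@](C(=O)/C=C(\C)C/C=C/C(C)(C)O)(CC(=O)OC)C1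
F4 | step 7 | (1R,5S,6S,9S)-9-[(tert-butyldimethylsilyl)oxy]-6-hydroxy-1-[(1E,4E)-6-hydroxy-2,6-dimethylhepta-1,4-dien-1-yl]-2-oxaspiro[4.5]dec-7-en-3-one | CC(C)(C)[Si](C)(C)O[C@@H]1C=C[C@H](O)[C@@]2(CC(=O)O[C@@H]2/C=C(\C)C/C=C/C(C)(C)O)C1
F5 | step 7 | (1R,5R,9S)-9-[(tert-butyldimethylsilyl)oxy]-1-[(1E,4E)-6-hydroxy-2,6-dimethylhepta-1,4-dien-1-yl]-2-oxaspiro[4.5]dec-7-ene-3,6-dione | CC(C)(C)[Si](C)(C)O[C@@H]1C=CC(=O)[C@@]2(CC(=O)O[C@@H]2/C=C(\C)C/C=C/C(C)(C)O)C1
F6 | step 7 | (1R,5R,9S)-9-hydroxy-1-[(1E,4E)-6-hydroxy-2,6-dimethylhepta-1,4-dien-1-yl]-2-oxaspiro[4.5]dec-7-ene-3,6-dione | O[C@@H]1C=CC(=O)[C@@]2(CC(=O)O[C@@H]2/C=C(\C)C/C=C/C(C)(C)O)C1
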